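The route rests on cutting benzene ring B of the dihydrobenzofuran at C7a–C3a and C5–C4. The key step exploits that this ring carries O1 on C7a, the carbinol C3 on C3a, prenyl on C7 and the chromone carbon on C5: a 3-alkoxy-4-prenyl-2-pyranone-6-carboxylate supplies C7a, C7, C6 and C5, and an ethyne already tied to the pyranone oxygen through C2 and C3 supplies C3a and C4. Heating joins diene and alkyne and expels CO2, closing the dihydrofuran and the arene in one operation with both stereocentres preset. The precursor is this pyranone ether, its two side-chain hydroxyls silylated; its ester later anchors ring C.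

Key step: step 11

Remark: compound 1 is taken as a catalogue chemical; locants C2–C7a are those of the dihydrobenzofuran of the target, which is trans-(2S,3S).

Step 1
Reactants: 1 3-hydroxy-2-oxo-2H-pyran-6-carboxylic acid
Product: 2 methyl 3-hydroxy-2-oxo-2H-pyran-6-carboxylate
Conditions: MeOH, H2SO4 (cat.), reflux
Reagents that add atoms: methanol, CO
Why: Fischer esterification of the carboxylic acid; the 2-pyranone ring and its enolic hydroxyl are stable to acidic methanol.

Step 2
Reactants: 2 methyl 3-hydroxy-2-oxo-2H-pyran-6-carboxylate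
Product: 3 methyl 3-(allyloxy)-2-oxo-2H-pyran-6-carboxylate
Conditions: allyl bromide, K2CO3, acetone, reflux
Reagents that add atoms: allyl bromide, C=CCBr
Why: Williamson O-alkylation of the acidic enolic hydroxyl (as its potassium salt) by a primary allylic bromide, carbonate being too weak a nucleophile to open the pyranone.

Step 3
Reactants: 3 methyl 3-(allyloxy)-2-oxo-2H-pyran-6-carboxylate
Product: 5 methyl 4-allyl-3-hydroxy-2-oxo-2H-pyran-6-carboxylate, via keto tautomer 4 (not isolated)
Conditions: o-dichlorobenzene, 180 °C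
Reagents that add atoms: none
Why: aromatic-type Claisen rearrangement of the allyl vinyl ether O–C3=C4, for which C4 is the only available terminus; tautomerisation of diketone 4 to the enol restores the pyranone.

Step 4
Reactants: 5 methyl 4-allyl-3-hydroxy-2-oxo-2H-pyran-6-carboxylate
Product: 6 methyl 3-hydroxy-4-(3-methylbut-2-en-1-yl)-2-oxo-2H-pyran-6-carboxylate
Conditions: 2-methylbut-2-ene (excess), (H2IMes)(PCy3)Cl2Ru=CHPh (second-generation Grubbs catalyst, 3 mol %), CH2Cl2, 40 °C
Reagents that add atoms: 2-methylbut-2-ene, CC=C(C)C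
Why: olefin cross-metathesis of the terminal allyl group with excess 2-methylbut-2-ene, the standard allyl-to-prenyl exchange; the electron-poor trisubstituted ring alkenes should not engage the ruthenium carbene.

Step 5
Reactants: 7 3-methylbut-2-enal; 8 ethynylmagnesium bromide
Product: 9 rac-5-methylhex-4-en-1-yn-3-ol
Conditions: THF, 0 °C; then aq. NH4Cl
Reagents that add atoms: none
Why: 1,2-addition of the alkynyl Grignard reagent to the enal carbonyl; the carbinol centre is formed racemic and is resolved in step 6.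

Step 6
Reactants: 9 rac-5-methylhex-4-en-1-yn-3-ol
Product: 10 (R)-5-methylhex-4-en-1-yn-3-ol
Conditions: Ti(OiPr)4, D-(−)-diisopropyl tartrate, t-BuOOH (0.6 equiv), 4 Å molecular sieves, CH2Cl2, −20 °C
Reagents that add atoms: none
Why: Sharpless kinetic resolution of a secondary allylic alcohol: with the D-tartrate ligand the titanium catalyst epoxidises the (S)-alcohol preferentially, so running slightly past half conversion should leave the (R)-alcohol enantiomerically enriched.

Step 7
Reactants: 10 (R)-5-methylhex-4-en-1-yn-3-ol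
Product: 11 (1S)-1-[(2R)-3,3-dimethyloxiran-2-yl]prop-2-yn-1-ol
Conditions: mCPBA, Na2HPO4 (buffer), CH2Cl2, 0 °C
Reagents that add atoms: 3-chloroperoxybenzoic acid, OOC(=O)c1cccc(Cl)c1
Why: hydroxyl-directed (Henbest) peracid epoxidation of the electron-rich trisubstituted alkene; allylic 1,3-strain against the cis-methyl holds the carbinol hydrogen in the alkene plane, so oxygen should be delivered syn to OH and give mainly the threo epoxy alcohol (oxirane carbon R), the minor erythro isomer being removed by chromatography after step 8.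

Step 8
Reactants: 11 (1S)-1-[(2R)-3,3-dimethyloxiran-2-yl]prop-2-yn-1-ol
Product: 12 tert-butyl({(1S)-1-[(2R)-3,3-dimethyloxiran-2-yl]prop-2-yn-1-yl}oxy)dimethylsilane
Conditions: TBSCl, imidazole, DMF, 0 °C → rt
Reagents that add atoms: tert-butyldimethylsilyl chloride, CC(C)(C)[Si](C)(C)Cl
Why: silylation of the secondary alcohol with silyl chloride and imidazole, conditions that leave the epoxide and the terminal alkyne untouched.

Step 9
Reactants: 6 methyl 3-hydroxy-4-(3-methylbut-2-en-1-yl)-2-oxo-2H-pyran-6-carboxylate; 12 tert-butyl({(1S)-1-[(2R)-3,3-dimethyloxiran-2-yl]prop-2-yn-1-yl}oxy)dimethylsilane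
Product: 13 methyl 3-{[(3S,4S)-4-(tert-butyldimethylsilyloxy)-2-hydroxy-2-methylhex-5-yn-3-yl]oxy}-4-(3-methylbut-2-en-1-yl)-2-oxo-2H-pyran-6-carboxylate
Conditions: 6 (1.3 equiv), Cs2CO3 (0.3 equiv), DMF, 80 °C
Reagents that add atoms: none
Why: base-catalysed epoxide opening by an aryloxide-type oxygen nucleophile, SN2 at the less substituted oxirane carbon with inversion, which turns the (R)-oxirane carbon into the (S)-configured ether carbon; the substoichiometric base lets excess acidic 6 protonate the tertiary alkoxide at once, so that it cannot attack the enol lactone or accept the silyl group.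

Step 10
Reactants: 13 methyl 3-{[(3S,4S)-4-(tert-butyldimethylsilyloxy)-2-hydroxy-2-methylhex-5-yn-3-yl]oxy}-4-(3-methylbut-2-en-1-yl)-2-oxo-2H-pyran-6-carboxylate
Product: 14 methyl 3-{[(3S,4S)-4-(tert-butyldimethylsilyloxy)-2-methyl-2-(triethylsilyloxy)hex-5-yn-3-yl]oxy}-4-(3-methylbut-2-en-1-yl)-2-oxo-2H-pyran-6-carboxylate
Conditions: Et3SiOTf, 2,6-lutidine, CH2Cl2, −78 → 0 °C
Reagents that add atoms: triethylsilyl trifluoromethanesulfonate, CC[Si](CC)(CC)OS(=O)(=O)C(F)(F)F
Why: silyl triflate silylation of the hindered tertiary alcohol with a hindered pyridine base; the cap removes the one nucleophile that could open the enol lactone or add to the alkyne while step 11 is heated, and it comes off in step 15.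

Step 11
Reactants: 14 methyl 3-{[(3S,4S)-4-(tert-butyldimethylsilyloxy)-2-methyl-2-(triethylsilyloxy)hex-5-yn-3-yl]oxy}-4-(3-methylbut-2-en-1-yl)-2-oxo-2H-pyran-6-carboxylate
Product: 16 methyl (2S,3S)-3-(tert-butyldimethylsilyloxy)-7-(3-methylbut-2-en-1-yl)-2-[2-(triethylsilyloxy)propan-2-yl]-2,3-dihydro-1-benzofuran-5-carboxylate, via bicyclic lactone adduct 15 (not isolated)
Conditions: o-dichlorobenzene (0.01 M), BHT (cat.), 170 °C
Reagents that add atoms: none
Why: thermal intramolecular [4+2] cycloaddition of the pyranone diene (C3=C4–C5=C6) with the tethered ethyne gives the 2-oxabicyclo[2.2.2]octadienone 15, which loses CO2 by retro-[4+2] to the arene; the closest known reaction type is the Diels–Alder/CO2-cycloreversion benzannulation of 2-pyranones with tethered alkynes. The dihydrofuran closes in the fused mode of an intramolecular Diels–Alder reaction with a three-atom tether (O1, C2, C3), the C7a–C3a bond being made to the inner alkyne carbon, and the benzene ring closes by the second σ-bond (C5–C4) followed by extrusion of the lactone bridge. No stereocentre is created in 16: the two bridgehead centres of 15 vanish on aromatisation, so both diastereomeric adducts converge, and C2 and C3 are carried unchanged from 14. The step needs regioselectivity, secured because the short tether allows only the orientation that joins the inner alkyne carbon to pyranone C3, and chemoselectivity for the alkyne over the prenyl alkene, which cannot reach the diene termini from C4. The two silyl ethers block loss of the benzylic oxygen and opening of the lactone at the reaction temperature.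

Step 12
Reactants: 17 2',4',6'-trihydroxyacetophenone
Product: 18 1-[2-hydroxy-4,6-bis(triisopropylsilyloxy)phenyl]ethan-1-one
Conditions: iPr3SiCl (2.2 equiv), imidazole, DMF, rt → 40 °C
Reagents that add atoms: triisopropylsilyl chloride, CC(C)[Si](Cl)(C(C)C)C(C)C
Why: phenol silylation; the 4-OH and one ortho-OH react while the remaining ortho-OH, hydrogen-bonded to the acetyl carbonyl, should stay free.

Step 13
Reactants: 16 methyl (2S,3S)-3-(tert-butyldimethylsilyloxy)-7-(3-methylbut-2-en-1-yl)-2-[2-(triethylsilyloxy)propan-2-yl]-2,3-dihydro-1-benzofuran-5-carboxylate; 18 1-[2-hydroxy-4,6-bis(triisopropylsilyloxy)phenyl]ethan-1-one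
Product: 19 1-[2-hydroxy-4,6-bis(triisopropylsilyloxy)phenyl]-3-{(2S,3S)-3-(tert-butyldimethylsilyloxy)-7-(3-methylbut-2-en-1-yl)-2-[2-(triethylsilyloxy)propan-2-yl]-2,3-dihydro-1-benzofuran-5-yl}propane-1,3-dione
Conditions: LiN(SiMe3)2 (3.5 equiv), THF, −78 → 40 °C; then AcOH
Reagents that add atoms: none
Why: crossed Claisen condensation between the lithium enolate of the phenoxide of 18 and the non-enolisable aryl ester, driven by deprotonation of the 1,3-diketone; the bulky aryl silyl ethers should withstand the methoxide released.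

Step 14
Reactants: 19 1-[2-hydroxy-4,6-bis(triisopropylsilyloxy)phenyl]-3-{(2S,3S)-3-(tert-butyldimethylsilyloxy)-7-(3-methylbut-2-en-1-yl)-2-[2-(triethylsilyloxy)propan-2-yl]-2,3-dihydro-1-benzofuran-5-yl}propane-1,3-dione
Product: 21 2-{(2S,3S)-3-(tert-butyldimethylsilyloxy)-7-(3-methylbut-2-en-1-yl)-2-[2-(triethylsilyloxy)propan-2-yl]-2,3-dihydro-1-benzofuran-5-yl}-5,7-bis(triisopropylsilyloxy)-4H-chromen-4-one, via hemiketal 20 (not isolated)
Conditions: p-TsOH·H2O (10 mol %), toluene, 50 °C
Reagents that add atoms: none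
Why: acid-catalysed cyclodehydration of an o-hydroxyaryl 1,3-diketone (hemiketal formation, then loss of water) to the 4H-chromen-4-one; catalytic acid in a non-nucleophilic solvent should spare the silyl ethers, benzylic ionisation being disfavoured by the acyl group para to the ring oxygen.

Step 15
Reactants: 21 2-{(2S,3S)-3-(tert-butyldimethylsilyloxy)-7-(3-methylbut-2-en-1-yl)-2-[2-(triethylsilyloxy)propan-2-yl]-2,3-dihydro-1-benzofuran-5-yl}-5,7-bis(triisopropylsilyloxy)-4H-chromen-4-one
Product: 22 2-[(2S,3S)-3-hydroxy-2-(2-hydroxypropan-2-yl)-7-(3-methylbut-2-en-1-yl)-2,3-dihydro-1-benzofuran-5-yl]-5,7-dihydroxy-4H-chromen-4-one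
Conditions: Bu4NF (6 equiv), AcOH (6 equiv), THF, 0 °C → rt
Reagents that add atoms: none
Why: fluoride-mediated cleavage of all four silyl ethers (Si–F bond formation), buffered with acetic acid so that neither base nor strong acid touches the benzylic carbinol or the prenyl group.

Compound list
1 | 3-hydroxy-2-oxo-2H-pyran-6-carboxylic acid | OC(=O)c1ccc(O)c(=O)o1 | starting material
2 | methyl 3-hydroxy-2-oxo-2H-pyran-6-carboxylate | COC(=O)c1ccc(O)c(=O)o1 | intermediate
3 | methyl 3-(allyloxy)-2-oxo-2H-pyran-6-carboxylate | COC(=O)c1ccc(OCC=C)c(=O)o1 | intermediate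
4 | methyl 4-allyl-2,3-dioxo-3,4-dihydro-2H-pyran-6-carboxylate (keto tautomer, racemic, not isolated) | COC(=O)C1=CC(CC=C)C(=O)C(=O)O1 | intermediate
5 | methyl 4-allyl-3-hydroxy-2-oxo-2H-pyran-6-carboxylate | COC(=O)c1cc(CC=C)c(O)c(=O)o1 | intermediate
6 | methyl 3-hydroxy-4-(3-methylbut-2-en-1-yl)-2-oxo-2H-pyran-6-carboxylate | COC(=O)c1cc(CC=C(C)C)c(O)c(=O)o1 | intermediate
7 | 3-methylbut-2-enal | CC(C)=CC=O | starting material
8 | ethynylmagnesium bromide | C#C[Mg]Br | starting material
9 | rac-5-methylhex-4-en-1-yn-3-ol | C#CC(O)C=C(C)C | intermediate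
10 | (R)-5-methylhex-4-en-1-yn-3-ol | C#C[C@H](O)C=C(C)C | intermediate
11 | (1S)-1-[(2R)-3,3-dimethyloxiran-2-yl]prop-2-yn-1-ol (threo) | C#C[C@H](O)[C@H]1OC1(C)C | intermediate
12 | tert-butyl({(1S)-1-[(2R)-3,3-dimethyloxiran-2-yl]prop-2-yn-1-yl}oxy)dimethylsilane | C#C[C@H](O[Si](C)(C)C(C)(C)C)[C@H]1OC1(C)C | intermediate
13 | methyl 3-{[(3S,4S)-4-(tert-butyldimethylsilyloxy)-2-hydroxy-2-methylhex-5-yn-3-yl]oxy}-4-(3-methylbut-2-en-1-yl)-2-oxo-2H-pyran-6-carboxylate | COC(=O)c1cc(CC=C(C)C)c(O[C@H](C(C)(C)O)[C@H](C#C)O[Si](C)(C)C(C)(C)C)c(=O)o1 | intermediate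
14 | methyl 3-{[(3S,4S)-4-(tert-butyldimethylsilyloxy)-2-methyl-2-(triethylsilyloxy)hex-5-yn-3-yl]oxy}-4-(3-methylbut-2-en-1-yl)-2-oxo-2H-pyran-6-carboxylate | COC(=O)c1cc(CC=C(C)C)c(O[C@H](C(C)(C)O[Si](CC)(CC)CC)[C@H](C#C)O[Si](C)(C)C(C)(C)C)c(=O)o1 | intermediate
15 | Diels–Alder adduct: 2-oxabicyclo[2.2.2]octa-5,7-dien-3-one with CO2Me on bridgehead C1, prenyl on C8, and the O–CH[C(CH3)2OSiEt3]–CH(OTBS) unit spanning bridgehead C4 and alkene carbon C5 (either bridgehead diastereomer, not isolated) | COC(=O)C12C=C(CC=C(C)C)C3(C(=O)O1)O[C@H](C(C)(C)O[Si](CC)(CC)CC)[C@@H](O[Si](C)(C)C(C)(C)C)C3=C2 | intermediate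
16 | methyl (2S,3S)-3-(tert-butyldimethylsilyloxy)-7-(3-methylbut-2-en-1-yl)-2-[2-(triethylsilyloxy)propan-2-yl]-2,3-dihydro-1-benzofuran-5-carboxylate | CC(C)=CCc1cc(C(=O)OC)cc2c1O[C@H](C(C)(C)O[Si](CC)(CC)CC)[C@H]2O[Si](C)(C)C(C)(C)C | intermediate
17 | 2',4',6'-trihydroxyacetophenone | CC(=O)c1c(O)cc(O)cc1O | starting material
18 | 1-[2-hydroxy-4,6-bis(triisopropylsilyloxy)phenyl]ethan-1-one | CC(=O)c1c(O)cc(O[Si](C(C)C)(C(C)C)C(C)C)cc1O[Si](C(C)C)(C(C)C)C(C)C | intermediate
19 | 1-[2-hydroxy-4,6-bis(triisopropylsilyloxy)phenyl]-3-{(2S,3S)-3-(tert-butyldimethylsilyloxy)-7-(3-methylbut-2-en-1-yl)-2-[2-(triethylsilyloxy)propan-2-yl]-2,3-dihydro-1-benzofuran-5-yl}propane-1,3-dione | CC(C)=CCc1cc(C(=O)CC(=O)c3c(O)cc(O[Si](C(C)C)(C(C)C)C(C)C)cc3O[Si](C(C)C)(C(C)C)C(C)C)cc2c1O[C@H](C(C)(C)O[Si](CC)(CC)CC)[C@H]2O[Si](C)(C)C(C)(C)C | intermediate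
20 | 2-hydroxy-2-aryl-5,7-bis(triisopropylsilyloxy)chroman-4-one hemiketal of 19 (aryl = the dihydrobenzofuran-5-yl group of 19; hemiketal carbon unassigned, not isolated) | CC(C)=CCc1cc(C3(O)CC(=O)c4c(O3)cc(O[Si](C(C)C)(C(C)C)C(C)C)cc4O[Si](C(C)C)(C(C)C)C(C)C)cc2c1O[C@H](C(C)(C)O[Si](CC)(CC)CC)[C@H]2O[Si](C)(C)C(C)(C)C | intermediate
21 | 2-{(2S,3S)-3-(tert-butyldimethylsilyloxy)-7-(3-methylbut-2-en-1-yl)-2-[2-(triethylsilyloxy)propan-2-yl]-2,3-dihydro-1-benzofuran-5-yl}-5,7-bis(triisopropylsilyloxy)-4H-chromen-4-one | CC(C)=CCc1cc(-c3cc(=O)c4c(o3)cc(O[Si](C(C)C)(C(C)C)C(C)C)cc4O[Si](C(C)C)(C(C)C)C(C)C)cc2c1O[C@H](C(C)(C)O[Si](CC)(CC)CC)[C@H]2O[Si](C)(C)C(C)(C)C | intermediate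
22 | 2-[(2S,3S)-3-hydroxy-2-(2-hydroxypropan-2-yl)-7-(3-methylbut-2-en-1-yl)-2,3-dihydro-1-benzofuran-5-yl]-5,7-dihydroxy-4H-chromen-4-one | CC(C)=CCc1cc(-c2cc(=O)c3c(O)cc(O)cc3o2)cc2c1O[C@H](C(C)(C)O)[C@H]2O | target

Total step count: 15 steps.
Longest linear sequence: 10 steps (steps 1–4, 9–11, 13–15; the branch through steps 5–8 is equally long).

Steps most likely to fail

Step 11. The cycloaddition of an unactivated alkyne may be slower than thermal decay of the substrate. The prenyl group on pyranone C4 crowds the bond-forming C3 terminus and offers allylic ene and radical pathways, so material may be lost by silanol elimination or oligomerisation before CO2 is expelled. The fallback takes the prenyl group out of the cycloaddition and installs it afterwards; it sets out from 2 and 12 and returns at 16.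
- Opening of 12 by 2 under the conditions of step 9 should give methyl 3-{[(3S,4S)-4-(tert-butyldimethylsilyloxy)-2-hydroxy-2-methylhex-5-yn-3-yl]oxy}-2-oxo-2H-pyran-6-carboxylate F1.
- Et3SiOTf and 2,6-lutidine should convert it into the bis-silyl ether F2.
- Heating F2 as in step 11 should give, through the prenyl-free bicyclic lactone adduct F3, methyl (2S,3S)-3-(tert-butyldimethylsilyloxy)-2-[2-(triethylsilyloxy)propan-2-yl]-2,3-dihydro-1-benzofuran-5-carboxylate F4.
- NBS in DMF should brominate the only position ortho to the ring oxygen and meta to the ester, giving the 7-bromo compound F5.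
- Stille coupling of F5 with tributyl(3-methylbut-2-en-1-yl)stannane and Pd(PPh3)4 in DMF should then deliver 16.

Step 9. Attack of the weakly nucleophilic, ortho-substituted pyranone oxyanion on the crowded oxirane CH may be so slow that base-induced degradation of 6 or silyl migration in the product takes over. The fallback replaces the epoxide by the more electrophilic cyclic sulfate, whose tertiary oxygen leaves as a non-nucleophilic sulfate; it sets out from 12 and returns at 13.
- Dilute HClO4 in aqueous THF at 0 °C should open 12 at the tertiary carbon, with retention at the CH–O centre, to give (3R,4S)-4-(tert-butyldimethylsilyloxy)-2-methylhex-5-yne-2,3-diol F6.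
- SOCl2 and Et3N should give the cyclic sulfite F7, and brief oxidation with RuCl3 (cat.) and NaIO4 at 0 °C the cyclic sulfate F8.
- The cesium salt of 6 (Cs2CO3, DMF, rt) should open F8 at the secondary carbon with inversion to give the cesium sulfate monoester F9.
- H2SO4 (cat.) with one equivalent of water in THF should hydrolyse F9 to 13.

Step 13. Acylation of the enolate by the electron-rich para-alkoxybenzoate may stall, while the methoxide set free slowly strips the phenolic silyl ethers and lowers the reactivity of the enolate further. The fallback moves the C–C bond formation into an intramolecular acyl shift; it sets out from 16 and returns at 19.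
- LiOH in THF–MeOH–H2O should saponify 16 to (2S,3S)-3-(tert-butyldimethylsilyloxy)-7-(3-methylbut-2-en-1-yl)-2-[2-(triethylsilyloxy)propan-2-yl]-2,3-dihydro-1-benzofuran-5-carboxylic acid F10.
- EDC·HCl and DMAP should esterify F10 with the free phenol of 18 to give the 2-acetyl-3,5-bis(triisopropylsilyloxy)phenyl ester F11.
- KOtBu in THF should induce the Baker–Venkataraman O→C acyl migration of F11 to 19.

Further compounds
F1 | step 11 | methyl 3-{[(3S,4S)-4-(tert-butyldimethylsilyloxy)-2-hydroxy-2-methylhex-5-yn-3-yl]oxy}-2-oxo-2H-pyran-6-carboxylate | COC(=O)c1ccc(O[C@H](C(C)(C)O)[C@H](C#C)O[Si](C)(C)C(C)(C)C)c(=O)o1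
F2 | step 11 | methyl 3-{[(3S,4S)-4-(tert-butyldimethylsilyloxy)-2-methyl-2-(triethylsilyloxy)hex-5-yn-3-yl]oxy}-2-oxo-2H-pyran-6-carboxylate | COC(=O)c1ccc(O[C@H](C(C)(C)O[Si](CC)(CC)CC)[C@H](C#C)O[Si](C)(C)C(C)(C)C)c(=O)o1
F3 | step 11 | prenyl-free bicyclic lactone adduct (analogue of 15 without the prenyl group) | COC(=O)C12C=CC3(C(=O)O1)O[C@H](C(C)(C)O[Si](CC)(CC)CC)[C@@H](O[Si](C)(C)C(C)(C)C)C3=C2
F4 | step 11 | methyl (2S,3S)-3-(tert-butyldimethylsilyloxy)-2-[2-(triethylsilyloxy)propan-2-yl]-2,3-dihydro-1-benzofuran-5-carboxylate | c1cc(C(=O)OC)cc2c1O[C@H](C(C)(C)O[Si](CC)(CC)CC)[C@H]2O[Si](C)(C)C(C)(C)C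
F5 | step 11 | methyl (2S,3S)-7-bromo-3-(tert-butyldimethylsilyloxy)-2-[2-(triethylsilyloxy)propan-2-yl]-2,3-dihydro-1-benzofuran-5-carboxylate | Brc1cc(C(=O)OC)cc2c1O[C@H](C(C)(C)O[Si](CC)(CC)CC)[C@H]2O[Si](C)(C)C(C)(C)C
F6 | step 9 | (3R,4S)-4-(tert-butyldimethylsilyloxy)-2-methylhex-5-yne-2,3-diol | C#C[C@H](O[Si](C)(C)C(C)(C)C)[C@@H](O)C(C)(C)O
F7 | step 9 | (5R)-5-[(1S)-1-(tert-butyldimethylsilyloxy)prop-2-yn-1-yl]-4,4-dimethyl-1,3,2-dioxathiolane 2-oxide | C#C[C@H](O[Si](C)(C)C(C)(C)C)[C@H]1OS(=O)OC1(C)C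
F8 | step 9 | (5R)-5-[(1S)-1-(tert-butyldimethylsilyloxy)prop-2-yn-1-yl]-4,4-dimethyl-1,3,2-dioxathiolane 2,2-dioxide | C#C[C@H](O[Si](C)(C)C(C)(C)C)[C@H]1OS(=O)(=O)OC1(C)C
F9 | step 9 | cesium (3S,4S)-4-(tert-butyldimethylsilyloxy)-3-{[6-(methoxycarbonyl)-4-(3-methylbut-2-en-1-yl)-2-oxo-2H-pyran-3-yl]oxy}-2-methylhex-5-yn-2-yl sulfate | COC(=O)c1cc(CC=C(C)C)c(O[C@H](C(C)(C)OS(=O)(=O)[O-])[C@H](C#C)O[Si](C)(C)C(C)(C)C)c(=O)o1.[Cs+]
F10 | step 13 | (2S,3S)-3-(tert-butyldimethylsilyloxy)-7-(3-methylbut-2-en-1-yl)-2-[2-(triethylsilyloxy)propan-2-yl]-2,3-dihydro-1-benzofuran-5-carboxylic acid | CC(C)=CCc1cc(C(=O)O)cc2c1O[C@H](C(C)(C)O[Si](CC)(CC)CC)[C@H]2O[Si](C)(C)C(C)(C)C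
F11 | step 13 | 2-acetyl-3,5-bis(triisopropylsilyloxy)phenyl (2S,3S)-3-(tert-butyldimethylsilyloxy)-7-(3-methylbut-2-en-1-yl)-2-[2-(triethylsilyloxy)propan-2-yl]-2,3-dihydro-1-benzofuran-5-carboxylate | CC(C)=CCc1cc(C(=O)Oc3cc(O[Si](C(C)C)(C(C)C)C(C)C)cc(O[Si](C(C)C)(C(C)C)C(C)C)c3C(C)=O)cc2c1O[C@H](C(C)(C)O[Si](CC)(CC)CC)[C@H]2O[Si](C)(C)C(C)(C)C
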